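**Retrosynthetic overview**

1. The C1'=C2' bond of the diene is cut to a silyl-protected (R)-2-methylchroman-2-carbaldehyde and a C15 allylic phosphonate (Horner–Wadsworth–Emmons); the phenol is freed last.
2. The phosphonate comes from 2-bromo-1,3,3-trimethylcyclohexene and one alkylborane, made once by hydroboration of (E)-3-methylpenta-2,4-dien-1-ol and used in two B-alkyl Suzuki–Miyaura couplings; the E-trisubstituted alkene is bought in with commercial (E)-3-methylpent-2-en-4-yn-1-ol.
3. The bromocyclohexene comes by one-carbon ring expansion from the dibromocarbene adduct of 1,2-dimethylcyclopentene. The enabling feature is the cyclopropane C1–C5–C6 fused to the cyclopentane in 6,6-dibromo-1,5-dimethylbicyclo[3.1.0]hexane, with an endo C6–Br bond and a methyl group on each bridgehead (C1, C5): loss of bromide opens the strained C1–C5 bond to a mirror-symmetric 2-bromoallyl cation, which AlMe3 methylates.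
4. The aldehyde comes from a 2-vinylchroman, made by Pd-catalysed asymmetric allylic etherification of a phenol allyl carbonate (sets C2); that carbonate comes from 2-bromo-4-(silyloxy)phenol and the second portion of the same alkylborane.
5. Ring order: cyclopentene to cyclohexene by ring expansion first, then the dihydropyran ring of the chroman; the benzene ring is bought.

Key step: step 2

Assumption: the (R,R) antipode of the bisphosphine ligand in step 12 is taken to give the 2R chroman; if the first run shows the opposite sense, the (S,S) antipode is used with no other change.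

**Route**

Step 1
Reactants: 1 1,2-dimethylcyclopent-1-ene
Product: 2 (1R,5S)-6,6-dibromo-1,5-dimethylbicyclo[3.1.0]hexane (meso, cis-fused)
Conditions: CHBr3, KOt-Bu, pentane, −20 to 0 °C; cold filtration, crude product kept below 0 °C and used at once
Reagents that add atoms: bromoform, BrC(Br)Br
Why: Dibromocarbene cyclopropanation: the electron-rich tetrasubstituted alkene should trap the carbene formed by α-elimination from bromoform stereospecifically to give the cis-fused meso adduct, and the cold non-polar medium should keep it from ionizing before step 2.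

Step 2
Reactants: 2 (1R,5S)-6,6-dibromo-1,5-dimethylbicyclo[3.1.0]hexane
Product: 4 2-bromo-1,3,3-trimethylcyclohex-1-ene, via allyl cation ion pair 3 (not isolated)
Conditions: AlMe3 (2 equiv), CH2Cl2/hexane, −78 to −20 °C; cold aqueous KNaC4H4O6 (potassium sodium tartrate) quench
Reagents that add atoms: trimethylaluminium, C[Al](C)C
Why: Proposed new method: Me3Al binds the endo bromine on C6 of 2 and its departure is concerted with disrotatory 2π-electrocyclic opening of the cyclopropane (the endo halide leaves as the C1–C5 fusion bond breaks), so that cyclopropane strain is released and the cyclopentane C1–C2–C3–C4–C5 is expanded by C6 to the 2-bromo-1,3-dimethylcyclohexenyl cation of ion pair 3, whose bromotrimethylaluminate counter-ion then transfers a methyl group to an allyl terminus. The closest known reaction types are the thermal and AgNO3- or AgClO4-promoted ring expansion of 6,6-dibromobicyclo[3.1.0]hexanes to 2-bromocyclohex-2-enyl derivatives with heteroatom nucleophiles and the C-methylation of tertiary and allylic halides by AlMe3; running both in one operation with a carbon nucleophile on a gem-dihalocyclopropane is the new element. No ring is closed: the six-membered ring arises by cleavage of the bond shared by the three- and five-membered rings. No stereocentre is created, since 4 is achiral. The step needs control of the site of methyl delivery and of substitution against proton loss: the first is guaranteed because cation 3 has a mirror plane through C6 and C3 that makes its two methyl-bearing termini identical (either attack gives the gem-dimethyl carbon next to the C–Br carbon and the tetrasubstituted alkene), and the second should be secured by the non-basic aluminate, the low temperature and the weakly coordinating solvent.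

Step 3
Reactants: 5 (2E)-3-methylpent-2-en-4-yn-1-ol
Product: 6 (2E)-3-methylpenta-2,4-dien-1-ol
Conditions: H2 (1 atm), Pd/CaCO3 poisoned with Pb(OAc)2 (Lindlar catalyst), quinoline, EtOAc, rt, stopped after 1 equiv H2
Reagents that add atoms: none
Why: Lindlar semihydrogenation: the poisoned palladium surface should reduce the terminal alkyne to the vinyl group and stop there, leaving the E-trisubstituted alkene and the allylic alcohol untouched.

Step 4
Reactants: 6 (2E)-3-methylpenta-2,4-dien-1-ol
Product: 7 9-{[(2E)-5-(9-borabicyclo[3.3.1]nonan-9-yl)-3-methylpent-2-en-1-yl]oxy}-9-borabicyclo[3.3.1]nonane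
Conditions: 9-BBN (0.5 M in THF, 2.2 equiv), 0 °C to rt, argon; the resulting THF solution of 7 is assayed by oxidation of an aliquot, stored under argon and divided between steps 5 and 10
Reagents that add atoms: 9-borabicyclo[3.3.1]nonane (9-BBN), B1C2CCCC1CCC2
Why: Hydroboration: the first equivalent of 9-BBN should be consumed by the hydroxyl group with loss of hydrogen, and the second should add in the anti-Markovnikov sense to the unhindered terminal CH2 of the monosubstituted vinyl group much faster than to the trisubstituted alkene, whose E-geometry is therefore carried over.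

Step 5
Reactants: 7 9-{[(2E)-5-(9-borabicyclo[3.3.1]nonan-9-yl)-3-methylpent-2-en-1-yl]oxy}-9-borabicyclo[3.3.1]nonane (THF solution from step 4, 1.3 equiv); 4 2-bromo-1,3,3-trimethylcyclohex-1-ene
Product: 8 (2E)-3-methyl-5-(2,6,6-trimethylcyclohex-1-en-1-yl)pent-2-en-1-ol
Conditions: Pd(OAc)2, SPhos, K3PO4·H2O, THF, 65 °C; then aqueous NaOH work-up
Reagents that add atoms: none
Why: B-alkyl Suzuki–Miyaura coupling: the primary alkyl group on boron should be transferred to palladium and coupled with the hindered alkenyl bromide under the bulky electron-rich biarylphosphine, the borinate O–B bond is hydrolysed on work-up, and the E-alkene is carried over unchanged.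

Step 6
Reactants: 8 (2E)-3-methyl-5-(2,6,6-trimethylcyclohex-1-en-1-yl)pent-2-en-1-ol
Product: 9 2-[(3E)-5-bromo-3-methylpent-3-en-1-yl]-1,3,3-trimethylcyclohex-1-ene
Conditions: CBr4, PPh3, CH2Cl2, 0 °C
Reagents that add atoms: carbon tetrabromide, BrC(Br)(Br)Br
Why: Appel bromination: bromide displaces the alkoxyphosphonium group at the primary allylic carbon under neutral conditions, so neither allylic transposition nor acid-promoted migration of the ring double bond is expected.

Step 7
Reactants: 9 2-[(3E)-5-bromo-3-methylpent-3-en-1-yl]-1,3,3-trimethylcyclohex-1-ene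
Product: 10 diethyl [(2E)-3-methyl-5-(2,6,6-trimethylcyclohex-1-en-1-yl)pent-2-en-1-yl]phosphonate
Conditions: P(OEt)3 (neat), 120 °C, EtBr distilled off
Reagents that add atoms: triethyl phosphite, CCOP(OCC)OCC
Why: Michaelis–Arbuzov reaction: SN2 attack of the phosphite on the primary allylic bromide followed by dealkylation by bromide should give the phosphonate with the E-geometry unchanged.

Step 8
Reactants: 11 hydroquinone (benzene-1,4-diol)
Product: 12 4-[(triisopropylsilyl)oxy]phenol
Conditions: TIPSCl (1 equiv), imidazole, hydroquinone (3 equiv), DMF, 0 °C to rt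
Reagents that add atoms: chlorotriisopropylsilane, CC(C)[Si](Cl)(C(C)C)C(C)C
Why: Statistical monosilylation: with the diol in excess the bulky silyl chloride should give mainly the mono-ether, and the surplus hydroquinone is washed out with water.

Step 9
Reactants: 12 4-[(triisopropylsilyl)oxy]phenol
Product: 13 2-bromo-4-[(triisopropylsilyl)oxy]phenol
Conditions: NBS, i-Pr2NH (10 mol %), CH2Cl2, 0 °C
Reagents that add atoms: N-bromosuccinimide, O=C1CCC(=O)N1Br
Why: Amine-catalysed electrophilic ortho-bromination: with the para position blocked, NBS should brominate next to the free hydroxyl group, which activates more strongly and is less shielded than the silyloxy group.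

Step 10
Reactants: 7 9-{[(2E)-5-(9-borabicyclo[3.3.1]nonan-9-yl)-3-methylpent-2-en-1-yl]oxy}-9-borabicyclo[3.3.1]nonane (THF solution from step 4, 1.3 equiv); 13 2-bromo-4-[(triisopropylsilyl)oxy]phenol
Product: 14 2-[(3E)-5-hydroxy-3-methylpent-3-en-1-yl]-4-[(triisopropylsilyl)oxy]phenol
Conditions: Pd(OAc)2, SPhos, K3PO4·H2O (excess, to cover the phenol), THF, 65 °C; then aqueous NaOH, neutralised with aqueous NH4Cl
Reagents that add atoms: none
Why: B-alkyl Suzuki–Miyaura coupling: the same primary alkylborane should couple with the aryl bromide (present as its phenoxide) to set the two-carbon tether, the borinate O–B bond is hydrolysed on work-up, and the E-alkene is carried over unchanged.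

Step 11
Reactants: 14 2-[(3E)-5-hydroxy-3-methylpent-3-en-1-yl]-4-[(triisopropylsilyl)oxy]phenol
Product: 16 (2E)-5-{2-hydroxy-5-[(triisopropylsilyl)oxy]phenyl}-3-methylpent-2-en-1-yl methyl carbonate, via bis-carbonate 15 (not isolated)
Conditions: ClCO2Me, pyridine, CH2Cl2, 0 °C; aqueous wash; then pyrrolidine, THF, 0 °C to rt
Reagents that add atoms: methyl chloroformate, COC(=O)Cl
Why: Acylation followed by chemoselective aminolysis: both hydroxyl groups are carbonated, and pyrrolidine should then cleave only the aryl carbonate, an activated ester with a phenoxide leaving group, while the alkyl allyl carbonate is inert to amines.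

Step 12
Reactants: 16 (2E)-5-{2-hydroxy-5-[(triisopropylsilyl)oxy]phenyl}-3-methylpent-2-en-1-yl methyl carbonate
Product: 17 (2R)-2-ethenyl-2-methyl-6-[(triisopropylsilyl)oxy]-3,4-dihydro-2H-chromene
Conditions: Pd2(dba)3·CHCl3 (2 mol %), (R,R)-DACH-phenyl bisphosphine ligand {N,N'-[(1R,2R)-cyclohexane-1,2-diyl]bis[2-(diphenylphosphanyl)benzamide]} (6 mol %), AcOH (1 equiv), CH2Cl2, rt
Reagents that add atoms: none
Why: Tsuji–Trost asymmetric allylic etherification: ionization of the carbonate gives a π-allylpalladium complex that the phenol attacks at its more substituted terminus in a 6-exo closure, and the chiral pocket of the (R,R)-ligand decides which face of the allyl unit is attacked, setting C2 as R.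

Step 13
Reactants: 17 (2R)-2-ethenyl-2-methyl-6-[(triisopropylsilyl)oxy]-3,4-dihydro-2H-chromene
Product: 19 (2R)-2-methyl-6-[(triisopropylsilyl)oxy]-3,4-dihydro-2H-chromene-2-carbaldehyde, via ozonide 18 (not isolated)
Conditions: O3, CH2Cl2, −78 °C (Sudan Red 7B end point); then PPh3, −78 °C to rt
Reagents that add atoms: ozone, [O-][O+]=O
Why: Ozonolysis with reductive work-up: the isolated monosubstituted alkene should react with ozone far faster than the silyloxy-substituted arene, and the quaternary stereocentre cannot epimerize because it bears no hydrogen.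

Step 14
Reactants: 10 diethyl [(2E)-3-methyl-5-(2,6,6-trimethylcyclohex-1-en-1-yl)pent-2-en-1-yl]phosphonate; 19 (2R)-2-methyl-6-[(triisopropylsilyl)oxy]-3,4-dihydro-2H-chromene-2-carbaldehyde
Product: 21 triisopropyl({(2R)-2-methyl-2-[(1E,3E)-4-methyl-6-(2,6,6-trimethylcyclohex-1-en-1-yl)hexa-1,3-dien-1-yl]-3,4-dihydro-2H-chromen-6-yl}oxy)silane, via lithiated phosphonate 20 (not isolated)
Conditions: n-BuLi, THF/HMPA, −78 °C; then 19, −78 °C to rt
Reagents that add atoms: none
Why: Horner–Wadsworth–Emmons olefination: the lithiated allylic phosphonate should add through its α-carbon to the non-enolizable α-quaternary aldehyde and eliminate to the E-alkene (HMPA favouring equilibration to the anti adduct), leaving the existing E-trisubstituted alkene and the C2 stereocentre untouched.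

Step 15
Reactants: 21 triisopropyl({(2R)-2-methyl-2-[(1E,3E)-4-methyl-6-(2,6,6-trimethylcyclohex-1-en-1-yl)hexa-1,3-dien-1-yl]-3,4-dihydro-2H-chromen-6-yl}oxy)silane
Product: 22 (2R)-2-methyl-2-[(1E,3E)-4-methyl-6-(2,6,6-trimethylcyclohex-1-en-1-yl)hexa-1,3-dien-1-yl]-3,4-dihydro-2H-chromen-6-ol
Conditions: TBAF, AcOH, THF, 0 °C to rt
Reagents that add atoms: none
Why: Fluoride-mediated desilylation: the aryl silyl ether should be cleaved by fluoride under acetic acid buffering, which avoids both acid-promoted ionization of the tertiary allylic ether and base-promoted air oxidation of the phenol.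

**Compound list**

1 | 1,2-dimethylcyclopent-1-ene | CC1=C(C)CCC1 | starting material
2 | (1R,5S)-6,6-dibromo-1,5-dimethylbicyclo[3.1.0]hexane (meso) | C[C@@]12CCC[C@]1(C)C2(Br)Br | intermediate
3 | 2-bromo-1,3-dimethylcyclohex-2-en-1-ylium bromotrimethylaluminate (ion pair) | CC1=C(Br)[C+](C)CCC1.C[Al-](C)(C)Br | intermediate
4 | 2-bromo-1,3,3-trimethylcyclohex-1-ene | CC1=C(Br)C(C)(C)CCC1 | intermediate
5 | (2E)-3-methylpent-2-en-4-yn-1-ol | OC/C=C(C)/C#C | starting material
6 | (2E)-3-methylpenta-2,4-dien-1-ol | OC/C=C(C)/C=C | intermediate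
7 | 9-{[(2E)-5-(9-borabicyclo[3.3.1]nonan-9-yl)-3-methylpent-2-en-1-yl]oxy}-9-borabicyclo[3.3.1]nonane | O(C/C=C(C)/CCB1C2CCCC1CCC2)B1C2CCCC1CCC2 | intermediate
8 | (2E)-3-methyl-5-(2,6,6-trimethylcyclohex-1-en-1-yl)pent-2-en-1-ol | OC/C=C(C)/CCC1=C(C)CCCC1(C)C | intermediate
9 | 2-[(3E)-5-bromo-3-methylpent-3-en-1-yl]-1,3,3-trimethylcyclohex-1-ene | BrC/C=C(C)/CCC1=C(C)CCCC1(C)C | intermediate
10 | diethyl [(2E)-3-methyl-5-(2,6,6-trimethylcyclohex-1-en-1-yl)pent-2-en-1-yl]phosphonate | CCOP(=O)(OCC)C/C=C(C)/CCC1=C(C)CCCC1(C)C | intermediate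
11 | hydroquinone (benzene-1,4-diol) | Oc1ccc(O)cc1 | starting material
12 | 4-[(triisopropylsilyl)oxy]phenol | Oc1ccc(O[Si](C(C)C)(C(C)C)C(C)C)cc1 | intermediate
13 | 2-bromo-4-[(triisopropylsilyl)oxy]phenol | Oc1ccc(O[Si](C(C)C)(C(C)C)C(C)C)cc1Br | intermediate
14 | 2-[(3E)-5-hydroxy-3-methylpent-3-en-1-yl]-4-[(triisopropylsilyl)oxy]phenol | OC/C=C(C)/CCc1cc(O[Si](C(C)C)(C(C)C)C(C)C)ccc1O | intermediate
15 | (2E)-5-{2-[(methoxycarbonyl)oxy]-5-[(triisopropylsilyl)oxy]phenyl}-3-methylpent-2-en-1-yl methyl carbonate | COC(=O)OC/C=C(C)/CCc1cc(O[Si](C(C)C)(C(C)C)C(C)C)ccc1OC(=O)OC | intermediate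
16 | (2E)-5-{2-hydroxy-5-[(triisopropylsilyl)oxy]phenyl}-3-methylpent-2-en-1-yl methyl carbonate | COC(=O)OC/C=C(C)/CCc1cc(O[Si](C(C)C)(C(C)C)C(C)C)ccc1O | intermediate
17 | (2R)-2-ethenyl-2-methyl-6-[(triisopropylsilyl)oxy]-3,4-dihydro-2H-chromene | C=C[C@@]1(C)CCc2cc(O[Si](C(C)C)(C(C)C)C(C)C)ccc2O1 | intermediate
18 | (2R)-2-methyl-2-(1,2,4-trioxolan-3-yl)-6-[(triisopropylsilyl)oxy]-3,4-dihydro-2H-chromene (both epimers at the trioxolane carbon) | O1OC(OC1)[C@@]1(C)CCc2cc(O[Si](C(C)C)(C(C)C)C(C)C)ccc2O1 | intermediate
19 | (2R)-2-methyl-6-[(triisopropylsilyl)oxy]-3,4-dihydro-2H-chromene-2-carbaldehyde | O=C[C@@]1(C)CCc2cc(O[Si](C(C)C)(C(C)C)C(C)C)ccc2O1 | intermediate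
20 | lithium (2E)-1-(diethoxyphosphoryl)-3-methyl-5-(2,6,6-trimethylcyclohex-1-en-1-yl)pent-2-en-1-ide | [Li+].CCOP(=O)(OCC)[CH-]/C=C(C)/CCC1=C(C)CCCC1(C)C | intermediate
21 | triisopropyl({(2R)-2-methyl-2-[(1E,3E)-4-methyl-6-(2,6,6-trimethylcyclohex-1-en-1-yl)hexa-1,3-dien-1-yl]-3,4-dihydro-2H-chromen-6-yl}oxy)silane | CC1=C(CC/C(C)=C/C=C/[C@@]2(C)CCc3cc(O[Si](C(C)C)(C(C)C)C(C)C)ccc3O2)C(C)(C)CCC1 | intermediate
22 | (2R)-2-methyl-2-[(1E,3E)-4-methyl-6-(2,6,6-trimethylcyclohex-1-en-1-yl)hexa-1,3-dien-1-yl]-3,4-dihydro-2H-chromen-6-ol | CC1=C(CC/C(C)=C/C=C/[C@@]2(C)CCc3cc(O)ccc3O2)C(C)(C)CCC1 | target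

**Step count and risks**

Total step count: 15. Longest linear sequence: 8 steps (steps 8, 9, 10, 11, 12, 13, 14 and 15, from hydroquinone; the sequence from 5 through steps 3, 4, 10, 11, 12, 13, 14 and 15 is of the same length).

Steps most likely to fail:

Step 2 (proposed new method). Proton loss from the allyl cation, or collapse of the ion pair to a tertiary allylic bromide that eliminates HBr, may outrun methyl transfer. The fallback uses known chemistry and keeps the ring expansion but separates it from the C–C bond formation. Setting out from 2, the cyclopropane would be opened with AgNO3 in buffered aqueous acetone (AgNO3-assisted solvolytic electrocyclic ring opening) to racemic 2-bromo-1,3-dimethylcyclohex-2-en-1-ol F1. This tertiary allylic alcohol would then be methylated with Me2TiCl2 (from Me2Zn and TiCl4, CH2Cl2, −40 to 0 °C), again through the symmetric cation, and the route is rejoined at 4.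

Step 5. β-Hydride elimination from the homoallylic alkylpalladium intermediate (driven by diene formation), slow coupling at the doubly flanked alkenyl bromide, or incomplete regiocontrol in the preceding diene hydroboration may erode the coupling. The fallback builds the trisubstituted alkene after the coupling by syn-carbometalation. Setting out from 4, a Negishi coupling with [4-(trimethylsilyl)but-3-yn-1-yl]zinc bromide F2 (from 4-bromo-1-(trimethylsilyl)but-1-yne and Zn dust; Pd(P(t-Bu)3)2, THF/NMP) would give trimethyl[4-(2,6,6-trimethylcyclohex-1-en-1-yl)but-1-yn-1-yl]silane F3. K2CO3 in MeOH would free 2-(but-3-yn-1-yl)-1,3,3-trimethylcyclohex-1-ene F4. Carboalumination catalysed by Cp2ZrCl2 (AlMe3, CH2Cl2) would give dimethyl[(1E)-2-methyl-4-(2,6,6-trimethylcyclohex-1-en-1-yl)but-1-en-1-yl]alumane F5, and its n-BuLi ate complex, lithium butyl(dimethyl)[(1E)-2-methyl-4-(2,6,6-trimethylcyclohex-1-en-1-yl)but-1-en-1-yl]aluminate F6, would be trapped with paraformaldehyde to rejoin the route at 8.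

Step 14. Poor E/Z control at the new double bond, γ-attack of the allyl anion, or stalling at the β-hydroxy phosphonate may lower the yield of the E,E-diene. The fallback is a Julia–Lythgoe olefination, in which a stereoconvergent reductive elimination replaces kinetic control. Setting out from 9, displacement with PhSO2Na in DMF would give {[(2E)-3-methyl-5-(2,6,6-trimethylcyclohex-1-en-1-yl)pent-2-en-1-yl]sulfonyl}benzene F7. Its lithio derivative, lithium (2E)-3-methyl-1-(phenylsulfonyl)-5-(2,6,6-trimethylcyclohex-1-en-1-yl)pent-2-en-1-ide F8 (n-BuLi, THF, −78 °C), would be added to 19 and acetylated in the same flask (Ac2O) to give (3E)-4-methyl-1-{(2R)-2-methyl-6-[(triisopropylsilyl)oxy]-3,4-dihydro-2H-chromen-2-yl}-2-(phenylsulfonyl)-6-(2,6,6-trimethylcyclohex-1-en-1-yl)hex-3-en-1-yl acetate F9 as a mixture of diastereomers. Na/Hg (Na2HPO4, MeOH/THF, −20 °C) would convert both diastereomers into the E-alkene and rejoin the route at 21.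

Further compounds
F1 | step 2 | racemic 2-bromo-1,3-dimethylcyclohex-2-en-1-ol | CC1=C(Br)C(C)(O)CCC1
F2 | step 5 | [4-(trimethylsilyl)but-3-yn-1-yl]zinc bromide | Br[Zn]CCC#C[Si](C)(C)C
F3 | step 5 | trimethyl[4-(2,6,6-trimethylcyclohex-1-en-1-yl)but-1-yn-1-yl]silane | C[Si](C)(C)C#CCCC1=C(C)CCCC1(C)C
F4 | step 5 | 2-(but-3-yn-1-yl)-1,3,3-trimethylcyclohex-1-ene | C#CCCC1=C(C)CCCC1(C)C
F5 | step 5 | dimethyl[(1E)-2-methyl-4-(2,6,6-trimethylcyclohex-1-en-1-yl)but-1-en-1-yl]alumane | C[Al](C)/C=C(C)/CCC1=C(C)CCCC1(C)C
F6 | step 5 | lithium butyl(dimethyl)[(1E)-2-methyl-4-(2,6,6-trimethylcyclohex-1-en-1-yl)but-1-en-1-yl]aluminate | [Li+].CCCC[Al-](C)(C)/C=C(C)/CCC1=C(C)CCCC1(C)C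
F7 | step 14 | {[(2E)-3-methyl-5-(2,6,6-trimethylcyclohex-1-en-1-yl)pent-2-en-1-yl]sulfonyl}benzene | O=S(=O)(C/C=C(C)/CCC1=C(C)CCCC1(C)C)c1ccccc1
F8 | step 14 | lithium (2E)-3-methyl-1-(phenylsulfonyl)-5-(2,6,6-trimethylcyclohex-1-en-1-yl)pent-2-en-1-ide | [Li+].O=S(=O)([CH-]/C=C(C)/CCC1=C(C)CCCC1(C)C)c1ccccc1
F9 | step 14 | (3E)-4-methyl-1-{(2R)-2-methyl-6-[(triisopropylsilyl)oxy]-3,4-dihydro-2H-chromen-2-yl}-2-(phenylsulfonyl)-6-(2,6,6-trimethylcyclohex-1-en-1-yl)hex-3-en-1-yl acetate (mixture of diastereomers at C1 and C2 of the hexenyl chain) | CC(=O)OC(C(/C=C(C)/CCC1=C(C)CCCC1(C)C)S(=O)(=O)c1ccccc1)[C@@]1(C)CCc2cc(O[Si](C(C)C)(C(C)C)C(C)C)ccc2O1
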